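Retrosynthetic overview
1. Target ⇐ its C12 epimer (oxidation, then reduction) ⇐ bromonium-triggered 5-exo cation–olefin cyclization with water capture at C7 of a decalin carrying a 2-methylhepta-1,5-dienyl chain; the chain comes from a C7 ketone (Corey–Peterson enal, catalytic allylboration, cross-metathesis).
2. C7 ketone ⇐ a 4,10-dimethyl-Δ4,Δ7-octalin-1-one: C1–Br by enol triflate → alkenyl bromide → HAT hydrogenation; 4β,5α-diol and C7 oxygen by α-face bis-epoxidation, then hydride and water opening.
3. Key disconnection: that dienone ⇐ a bicyclo[5.3.0] dienol by a HAT-initiated semipinacol shift. Ring A (C1–C5 + C10) arises by one-carbon expansion of the cyclopentene ring C1–C5 of cis-jasmone, C10 being inserted between C1 and C5, while the cycloheptadiene contracts to ring B.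
4. Enabling feature: in ring A the methyl-bearing quaternary C10 lies between C1 (later CHBr) and C5. A tertiary, doubly allylic C1–OH flanked by the C4=C5 alkene and an exocyclic C10 methylene lets alkenyl carbon C5 migrate, and the C6–C7=C8–C9 tether relays the C1 configuration to C10.
5. Ring order: cyclopentene (bought) → seven-membered ring (metathesis) → rings A and B together (key step) → bromocyclopentane (last C–C bond).

Key step: step 4

Remark: decalin atoms are numbered C1–C10 (C10 methyl-bearing ring-fusion carbon, C5 hydroxylated ring-fusion carbon, C1 = CHBr, C4 = C(OH)CH3, C7 = carbinol carrying the cyclopentane), cyclopentane atoms C11 (on C7), C12 (CHOH), C13, C14 (CHBr), C15 (CMe2); β is the face of the C10 methyl group. 2-Bromopenta-1,4-diene is assumed not purchasable and is made in step 1; ligand enantiomers are named by analogy, the SMILES give the configuration intended.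

Step 1
Reactants: 1 2,3-dibromopropene; 2 vinylmagnesium bromide
Product: 3 2-bromopenta-1,4-diene
Conditions: CuI (5 mol%), THF, 0 → 23 °C
Reagents that add atoms: none
Why: Copper-catalysed allylic substitution of the allylic bromide by the vinyl Grignard reagent should leave the vinylic C–Br bond untouched.

Step 2
Reactants: 3 2-bromopenta-1,4-diene; 4 cis-jasmone
Product: 7 (1R)-3-methyl-1-(penta-1,4-dien-2-yl)-2-[(2Z)-pent-2-en-1-yl]cyclopent-2-en-1-ol, via penta-1,4-dien-2-yllithium 5 (not isolated), via bromo(penta-1,4-dien-2-yl)zinc 6 (not isolated)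
Conditions: 3, t-BuLi (2 equiv), Et2O, −78 °C; ZnBr2, −78 → 0 °C; then 4, Ti(OiPr)4 (1.2 equiv), trans-1,2-bis(hydroxycamphorsulfonamido)cyclohexane (10 mol%, enantiomer giving the (R)-alcohol), N,N,N′,N′-tetraethylethylenediamine, toluene, 23 °C
Reagents that add atoms: none
Why: Titanium/bis(sulfonamide)-diol-catalysed enantioselective 1,2-addition of an alkenylzinc to an α-substituted cyclopentenone (catalytic asymmetric ketone alkenylation) should set the C1 carbinol (R), the catalyst distinguishing the sp2 α-carbon C5 from the CH2 flank.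

Step 3
Reactants: 7 (1R)-3-methyl-1-(penta-1,4-dien-2-yl)-2-[(2Z)-pent-2-en-1-yl]cyclopent-2-en-1-ol
Product: 8 (8aR)-3-methyl-8-methylidene-1,2,4,7,8,8a-hexahydroazulen-8a-ol
Conditions: RuCl2(=CHPh)(PCy3)2 (first-generation Grubbs catalyst, 5 mol%), CH2Cl2 (0.005 M), 40 °C
Reagents that add atoms: none
Why: Ring-closing metathesis should join only the monosubstituted and the cis-disubstituted alkene (the first-generation catalyst ignores the 1,1-disubstituted and tetrasubstituted alkenes), closing the seven-membered ring with loss of but-1-ene.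

Step 4
Reactants: 8 (8aR)-3-methyl-8-methylidene-1,2,4,7,8,8a-hexahydroazulen-8a-ol
Product: 9 (8aR)-4,8a-dimethyl-3,5,8,8a-tetrahydronaphthalen-1(2H)-one (C1 ketone, Δ4, Δ7, 10β-methyl)
Conditions: Co(C36H52N2O2) [divalent cobalt complex of N,N′-bis(3,5-di-tert-butylsalicylidene)cyclohexane-1,2-diamine, 5 mol%], N-fluoro-2,4,6-trimethylpyridinium triflate (1.3 equiv), PhSiH3 (1.2 equiv), acetone, 0 °C
Reagents that add atoms: none
Why: The cobalt hydride formed from silane and oxidant transfers a hydrogen atom to the exocyclic methylene (making the C10 methyl and a tertiary C10 radical), the radical is oxidised through an alkyl tetravalent cobalt species to a cation equivalent, and alkenyl carbon C5 migrates from carbinol C1 to C10 through a cyclopropylcarbinyl-type bridge while C1–OH becomes the C1 ketone. The closest known reaction type is the HAT-initiated radical-polar crossover semipinacol rearrangement of tertiary allylic alcohols, the catalytic counterpart of the semipinacol ring expansion of 1-alkenylcycloalkanols. Ring A closes by ring expansion (the cyclopentene C1–C5 takes up C10 between C1 and C5) and ring B by the complementary contraction of the seven-membered ring, both through the same 1,2-alkenyl shift. The new stereocentre C10 is controlled by the C1 carbinol (1,2-chirality transfer): C10 can bond to C5 only on the cyclopentene face on which it already sits, and the C6–C7=C8–C9 tether forces C9 to the side of C6, so the methyl ends on the other side. The step needs hydrogen-atom transfer to the 1,1-disubstituted alkene only (cis-disubstituted and tetrasubstituted alkenes are far slower acceptors) and migration of C5 rather than C2, which the higher migratory aptitude of the alkenyl carbon secures.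

Step 5
Reactants: 9 (8aR)-4,8a-dimethyl-3,5,8,8a-tetrahydronaphthalen-1(2H)-one
Product: 10 (8aR)-4,8a-dimethyl-3,5,8,8a-tetrahydronaphthalen-1-yl trifluoromethanesulfonate
Conditions: KN(SiMe3)2, THF, −78 °C; PhNTf2
Reagents that add atoms: N-phenylbis(trifluoromethanesulfonimide), O=S(=O)(N(c1ccccc1)S(=O)(=O)C(F)(F)F)C(F)(F)F
Why: Enolisation can occur only towards C2 (C10 is quaternary) and O-triflation of the potassium enolate should give the enol triflate.

Step 6
Reactants: 10 (8aR)-4,8a-dimethyl-3,5,8,8a-tetrahydronaphthalen-1-yl trifluoromethanesulfonate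
Product: 11 (8aR)-1-bromo-4,8a-dimethyl-3,5,8,8a-tetrahydronaphthalene
Conditions: Ni(C8H12)2 (zerovalent nickel, 10 mol%), LiBr (3 equiv), N,N-dimethylacetamide/THF, 23 °C
Reagents that add atoms: lithium bromide, [Li+].[Br-]
Why: Nickel-catalysed triflate-to-halide exchange of enol triflates (oxidative addition, bromide exchange, reductive elimination) should give the alkenyl bromide without touching the other alkenes.

Step 7
Reactants: 11 (8aR)-1-bromo-4,8a-dimethyl-3,5,8,8a-tetrahydronaphthalene
Product: 12 1-bromo-4α,5α:7α,8α-diepoxy-4β,10β-dimethyl-Δ1-octalin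
Conditions: mCPBA (2.3 equiv), NaHCO3, CH2Cl2, 0 °C
Reagents that add atoms: 3-chloroperoxybenzoic acid, OOC(=O)c1cccc(Cl)c1
Why: Prilezhaev epoxidation should spare the electron-poor bromoalkene and attack both other alkenes anti to the pseudo-axial C10 methyl, giving the 4α,5α- and 7α,8α-epoxides.

Step 8
Reactants: 12 1-bromo-4α,5α:7α,8α-diepoxy-4β,10β-dimethyl-Δ1-octalin
Product: 14 1-bromo-4α,10β-dimethyl-Δ1-octalin-4β,5α,7α-triol, via 1-bromo-4α,5α-epoxy-4β,10β-dimethyl-Δ1-octalin-7α-ol 13 (not isolated)
Conditions: LiAlH4, Et2O, 0 °C; then 0.5 M HClO4, THF/H2O, 23 °C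
Reagents that add atoms: water, O
Why: Hydride should open the disubstituted 7α,8α-epoxide trans-diaxially at C8 (Fürst–Plattner rule) to the 7α-alcohol while the tetrasubstituted epoxide is inert, and acid then opens the 4α,5α-epoxide trans-diaxially by water attack at C4 from the β face, setting C4 (4β-OH, 4α-CH3) and C5 (5α-OH).

Step 9
Reactants: 14 1-bromo-4α,10β-dimethyl-Δ1-octalin-4β,5α,7α-triol
Product: 15 1β-bromo-4α,10β-dimethyl-trans-decalin-4β,5α,7α-triol
Conditions: Mn(C11H19O2)3 [tris(dipivaloylmethanato)manganese, trivalent manganese, 10 mol%], PhSiH3, t-BuOOH, i-PrOH, 23 °C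
Reagents that add atoms: none
Why: Mukaiyama-type HAT hydrogenation of the bromoalkene (hydrogen atom to C2, α-bromo radical at C1, second hydrogen delivered axially from the α face) should give the thermodynamically preferred equatorial 1β-bromide and keep the C–Br bond that metal/hydrogen conditions would cleave.

Step 10
Reactants: 15 1β-bromo-4α,10β-dimethyl-trans-decalin-4β,5α,7α-triol
Product: 16 1β-bromo-4β,5α-dihydroxy-4α,10β-dimethyl-trans-decalin-7-one
Conditions: Dess–Martin periodinane, NaHCO3, CH2Cl2, 0 → 23 °C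
Reagents that add atoms: none
Why: Dess–Martin oxidation should convert the only secondary alcohol and leave the tertiary ones untouched.

Step 11
Reactants: 17 propanal; 18 tert-butylamine
Product: 20 N-tert-butyl-2-(trimethylsilyl)propan-1-imine, via N-tert-butylpropan-1-imine 19 (not isolated)
Conditions: K2CO3, 0 °C; then LiN(iPr)2, THF, −78 °C; Me3SiCl
Reagents that add atoms: chlorotrimethylsilane, C[Si](C)(C)Cl
Why: Imine condensation followed by C-silylation of the lithio-azaenolate should give the α-silyl aldimine needed for the Peterson olefination.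

Step 12
Reactants: 16 1β-bromo-4β,5α-dihydroxy-4α,10β-dimethyl-trans-decalin-7-one; 20 N-tert-butyl-2-(trimethylsilyl)propan-1-imine
Product: 22 2-(1β-bromo-4β,5α-dihydroxy-4α,10β-dimethyl-trans-decalin-7-ylidene)propanal (E/Z mixture), via N-tert-butyl-2-(decalin-7-ylidene)propan-1-imine 21 (not isolated)
Conditions: 20 (3.5 equiv), LiN(iPr)2, THF, −78 °C; 16, −78 → 0 °C; then aqueous oxalic acid, 23 °C
Reagents that add atoms: water, O
Why: Corey–Peterson olefination (addition of the lithiated α-silyl imine to the unhindered C7 ketone, silanolate elimination, imine hydrolysis) should give the tetrasubstituted enal; C7 is planar here, so the E/Z mixture is inconsequential, and the tertiary hydroxyls ride through as lithium alkoxides.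

Step 13
Reactants: 22 2-(1β-bromo-4β,5α-dihydroxy-4α,10β-dimethyl-trans-decalin-7-ylidene)propanal
Product: 23 (12S)-2-(1β-bromo-4β,5α-dihydroxy-4α,10β-dimethyl-trans-decalin-7-ylidene)hex-5-en-3-ol
Conditions: allylboronic acid pinacol ester, (S)-TRIP phosphoric acid (5 mol%), toluene, −30 °C; aqueous work-up
Reagents that add atoms: 2-allyl-4,4,5,5-tetramethyl-1,3,2-dioxaborolane, C=CCB1OC(C)(C)C(C)(C)O1
Why: Chiral phosphoric-acid-catalysed allylboration through a closed six-membered transition state should set C12 (S) by catalyst control, independent of the remote decalin.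

Step 14
Reactants: 23 (12S)-2-(1β-bromo-4β,5α-dihydroxy-4α,10β-dimethyl-trans-decalin-7-ylidene)hex-5-en-3-ol
Product: 24 (12S)-2-(1β-bromo-4β,5α-dihydroxy-4α,10β-dimethyl-trans-decalin-7-ylidene)-6-methylhept-5-en-3-ol
Conditions: 2-methylbut-2-ene (excess), RuCl2(=CHPh)(PCy3)(H2IMes) (second-generation Grubbs catalyst, 5 mol%), CH2Cl2, 40 °C
Reagents that add atoms: 2-methylbut-2-ene, CC=C(C)C
Why: Olefin cross-metathesis of the terminal alkene with 2-methylbut-2-ene should install the trisubstituted C14=C15 alkene, the tetrasubstituted C7=C11 alkene being inert.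

Step 15
Reactants: 24 (12S)-2-(1β-bromo-4β,5α-dihydroxy-4α,10β-dimethyl-trans-decalin-7-ylidene)-6-methylhept-5-en-3-ol
Product: 25 12-O-triethylsilyl ether of 24
Conditions: Et3SiCl, imidazole, DMF, 0 °C
Reagents that add atoms: chlorotriethylsilane, CC[Si](Cl)(CC)CC
Why: Selective silylation of the secondary allylic alcohol (the tertiary ones do not react) should block 5-endo bromoetherification in the next step.

Step 16
Reactants: 25 12-O-triethylsilyl ether of 24
Product: 27 12-epi-target (C12–OH cis to the C11 methyl), via 12-O-triethylsilyl-12-epi-target 26 (not isolated)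
Conditions: N-bromosuccinimide (1.05 equiv), (CF3)2CHOH/H2O (20:1), −20 °C, dark; then Bu4NF, THF, 23 °C
Reagents that add atoms: N-bromosuccinimide, BrN1C(=O)CCC1=O; water, O
Why: Proposed new method: bromonium formation at the unhindered C14=C15 alkene, 5-exo attack of C11 of the C7=C11 alkene on C15 anti to bromine and axial capture of the tertiary C7 cation by water (7α-OH, cyclopentyl equatorial) should build the bromocyclopentane, the closest known reaction type being the bromonium-induced cation–olefin (polyene) cyclization, diverted here to the 5-exo mode because 6-endo closure would put the cation at C11 next to the C12 oxygen; C11 is set from C12 by allylic 1,3-strain (C12–H eclipses the alkene, so the silyloxy group ends cis to the C11 methyl) and C14 by an envelope transition state with bromine pseudo-equatorial and cis to the bulky C7 substituent; fluoride then removes the silyl group.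

Step 17
Reactants: 27 12-epi-target
Product: 28 12-ketone (1β,14-dibromo-4β,5α,7α-trihydroxy compound with C12=O)
Conditions: Dess–Martin periodinane, NaHCO3, CH2Cl2, 0 °C
Reagents that add atoms: none
Why: Dess–Martin oxidation of the only secondary alcohol should give the β-bromo ketone under neutral, non-enolising conditions.

Step 18
Reactants: 28 12-ketone
Product: 29 target, CNP0390567.2
Conditions: NaBH4, CeCl3·7H2O, MeOH, −78 °C
Reagents that add atoms: none
Why: Luche reduction should deliver hydride from the face of the C11 methyl, anti to the decalinyl group and the C14 bromide, so the new C12–OH is cis to both (net inversion of C12), which is the target.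

Compound list
1 | 2,3-dibromopropene | C=C(Br)CBr | starting material
2 | vinylmagnesium bromide | C=C[Mg]Br | starting material
3 | 2-bromopenta-1,4-diene | C=C(Br)CC=C | intermediate
4 | cis-jasmone, 3-methyl-2-[(2Z)-pent-2-en-1-yl]cyclopent-2-en-1-one | CC/C=C\CC1=C(C)CCC1=O | starting material
5 | penta-1,4-dien-2-yllithium | [Li]C(=C)CC=C | intermediate
6 | bromo(penta-1,4-dien-2-yl)zinc | Br[Zn]C(=C)CC=C | intermediate
7 | (1R)-3-methyl-1-(penta-1,4-dien-2-yl)-2-[(2Z)-pent-2-en-1-yl]cyclopent-2-en-1-ol | CC/C=C\CC1=C(C)CC[C@@]1(O)C(=C)CC=C | intermediate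
8 | (8aR)-3-methyl-8-methylidene-1,2,4,7,8,8a-hexahydroazulen-8a-ol | C1C=CCC(=C)[C@]2(O)CCC(C)=C12 | intermediate
9 | (8aR)-4,8a-dimethyl-3,5,8,8a-tetrahydronaphthalen-1(2H)-one | C1C=CC[C@@]2(C)C(=O)CCC(C)=C12 | intermediate
10 | (8aR)-4,8a-dimethyl-3,5,8,8a-tetrahydronaphthalen-1-yl trifluoromethanesulfonate | C1C=CC[C@@]2(C)C(OS(=O)(=O)C(F)(F)F)=CCC(C)=C12 | intermediate
11 | (8aR)-1-bromo-4,8a-dimethyl-3,5,8,8a-tetrahydronaphthalene | C1C=CC[C@@]2(C)C(Br)=CCC(C)=C12 | intermediate
12 | 1-bromo-4α,5α:7α,8α-diepoxy-4β,10β-dimethyl-Δ1-octalin | C1[C@H]2O[C@H]2C[C@@]3(C)C(Br)=CC[C@@]4(C)O[C@@]134 | intermediate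
13 | 1-bromo-4α,5α-epoxy-4β,10β-dimethyl-Δ1-octalin-7α-ol | O[C@H]1CC[C@@]2(C)C(Br)=CC[C@@]3(C)O[C@@]23C1 | intermediate
14 | 1-bromo-4α,10β-dimethyl-Δ1-octalin-4β,5α,7α-triol | O[C@H]1CC[C@@]2(C)C(Br)=CC[C@](C)(O)[C@]2(O)C1 | intermediate
15 | 1β-bromo-4α,10β-dimethyl-trans-decalin-4β,5α,7α-triol | O[C@H]1CC[C@@]2(C)[C@H](Br)CC[C@](C)(O)[C@]2(O)C1 | intermediate
16 | 1β-bromo-4β,5α-dihydroxy-4α,10β-dimethyl-trans-decalin-7-one | O=C1CC[C@@]2(C)[C@H](Br)CC[C@](C)(O)[C@]2(O)C1 | intermediate
17 | propanal | CCC=O | starting material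
18 | tert-butylamine | CC(C)(C)N | starting material
19 | N-tert-butylpropan-1-imine | CCC=NC(C)(C)C | intermediate
20 | N-tert-butyl-2-(trimethylsilyl)propan-1-imine | CC(C=NC(C)(C)C)[Si](C)(C)C | intermediate
21 | N-tert-butyl-2-(1β-bromo-4β,5α-dihydroxy-4α,10β-dimethyl-trans-decalin-7-ylidene)propan-1-imine | CC(C)(C)N=CC(C)=C1CC[C@@]2(C)[C@H](Br)CC[C@](C)(O)[C@]2(O)C1 | intermediate
22 | 2-(1β-bromo-4β,5α-dihydroxy-4α,10β-dimethyl-trans-decalin-7-ylidene)propanal | O=CC(C)=C1CC[C@@]2(C)[C@H](Br)CC[C@](C)(O)[C@]2(O)C1 | intermediate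
23 | (12S)-2-(1β-bromo-4β,5α-dihydroxy-4α,10β-dimethyl-trans-decalin-7-ylidene)hex-5-en-3-ol | C=CC[C@H](O)C(C)=C1CC[C@@]2(C)[C@H](Br)CC[C@](C)(O)[C@]2(O)C1 | intermediate
24 | (12S)-2-(1β-bromo-4β,5α-dihydroxy-4α,10β-dimethyl-trans-decalin-7-ylidene)-6-methylhept-5-en-3-ol | CC(C)=CC[C@H](O)C(C)=C1CC[C@@]2(C)[C@H](Br)CC[C@](C)(O)[C@]2(O)C1 | intermediate
25 | 12-O-triethylsilyl ether of 24 | CC(C)=CC[C@H](O[Si](CC)(CC)CC)C(C)=C1CC[C@@]2(C)[C@H](Br)CC[C@](C)(O)[C@]2(O)C1 | intermediate
26 | 12-O-triethylsilyl-12-epi-target | CC1(C)[C@@H](Br)C[C@H](O[Si](CC)(CC)CC)[C@@]1(C)[C@]1(O)CC[C@@]2(C)[C@H](Br)CC[C@](C)(O)[C@]2(O)C1 | intermediate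
27 | 12-epi-target (C12–OH cis to C11 methyl, trans to C14–Br) | CC1(C)[C@@H](Br)C[C@H](O)[C@@]1(C)[C@]1(O)CC[C@@]2(C)[C@H](Br)CC[C@](C)(O)[C@]2(O)C1 | intermediate
28 | 12-ketone: 1β,14-dibromo-4β,5α,7α-trihydroxy-4α,10β-dimethyl-7β-(3-bromo-1,2,2-trimethyl-5-oxocyclopentyl) trans-decalin | CC1(C)[C@@H](Br)CC(=O)[C@@]1(C)[C@]1(O)CC[C@@]2(C)[C@H](Br)CC[C@](C)(O)[C@]2(O)C1 | intermediate
29 | target: 1β-bromo-7β-(3-bromo-5-hydroxy-1,2,2-trimethylcyclopentyl)-4α,10β-dimethyl-trans-decalin-4β,5α,7α-triol, cyclopentane Br and OH cis to each other and to the C7 bond | CC1(C)[C@@H](Br)C[C@@H](O)[C@@]1(C)[C@]1(O)CC[C@@]2(C)[C@H](Br)CC[C@](C)(O)[C@]2(O)C1 | target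

Total step count: 18. Longest linear sequence: 17 steps (steps 1–10 and 12–18; step 11 is a one-step branch).

Steps most likely to fail
1. Step 16 (Proposed new method). The closure may be lost to bromination of the tetrasubstituted alkene, to 6-endo closure, or to ring expansion or elimination of the C7 cation before water arrives. Fallback from 16, returning at 29: aldol addition of the lithium enolate of 3-bromo-4,4,5-trimethylcyclopent-2-en-1-one (LiN(iPr)2, CeCl3, THF, −78 °C) to the C7 ketone from the equatorial direction should give the aldol adduct 7β-(3-bromo-1,2,2-trimethyl-5-oxocyclopent-3-enyl) triol F1. This addition is not expected to control C11, so the C11 epimers must be separated. Luche reduction anti to the decalinyl group should give the allylic alcohol F2, and HAT hydrogenation of the bromoalkene under the conditions of step 9, with hydrogen delivered to C14 anti to the decalinyl group, should give 29.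
2. Step 4. The shift may be pre-empted by ionisation of the doubly allylic alcohol, epoxide closure onto C10, or hydrogen-atom transfer to the wrong alkene. Fallback from 8, returning at 9: Markovnikov HAT hydrochlorination of the exocyclic methylene (Co(C36H52N2O2), p-toluenesulfonyl chloride, PhSiH3) should give the tertiary chloride 8-chloro-3,8-dimethyl-1,2,4,7,8,8a-hexahydroazulen-8a-ol F3. Silver-assisted ionisation (AgBF4, 2,6-di-tert-butylpyridine, CH2Cl2, −78 °C) then triggers the same 1,2-alkenyl shift as a halohydrin semipinacol rearrangement to 9.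
3. Step 2. Facial discrimination at the ketone may be poor, or the in situ alkenylzinc may transfer slowly and let the uncatalysed racemic addition compete. Fallback from 3 and 4, returning at 7: addition of the alkenylcerium reagent (from 5 and CeCl3, THF, −78 °C) to 4 should give the racemic carbinol rac-3-methyl-1-(penta-1,4-dien-2-yl)-2-[(2Z)-pent-2-en-1-yl]cyclopent-2-en-1-ol F4. Its enantiomers are separated by preparative chromatography on a chiral stationary phase, and the (R)-enantiomer is 7.

Further compounds
F1 | step 16 | 7β-(3-bromo-1,2,2-trimethyl-5-oxocyclopent-3-enyl)-1β-bromo-4α,10β-dimethyl-trans-decalin-4β,5α,7α-triol | CC1(C)C(Br)=CC(=O)[C@@]1(C)[C@]1(O)CC[C@@]2(C)[C@H](Br)CC[C@](C)(O)[C@]2(O)C1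
F2 | step 16 | 7β-(3-bromo-5-hydroxy-1,2,2-trimethylcyclopent-3-enyl)-1β-bromo-4α,10β-dimethyl-trans-decalin-4β,5α,7α-triol | CC1(C)C(Br)=C[C@@H](O)[C@@]1(C)[C@]1(O)CC[C@@]2(C)[C@H](Br)CC[C@](C)(O)[C@]2(O)C1
F3 | step 4 | (8aS)-8-chloro-3,8-dimethyl-1,2,4,7,8,8a-hexahydroazulen-8a-ol | C1C=CCC(C)(Cl)[C@]2(O)CCC(C)=C12
F4 | step 2 | rac-3-methyl-1-(penta-1,4-dien-2-yl)-2-[(2Z)-pent-2-en-1-yl]cyclopent-2-en-1-ol | CC/C=C\CC1=C(C)CCC1(O)C(=C)CC=C
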